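**Strategy.** The tetralone carbocycle is cut at C2–C3 and C1–C8a (tetralone numbering). The feature used is the para-dioxygenated benzenoid ring (C5–OH, C8–OH): in its quinone form the C4a=C8a bond and a C3=C4 vinyl group that already carries the naphthyl unit make an electron-poor diene. A vinylquinone Diels–Alder reaction with 1,1-bis(methylsulfanyl)ethene, whose two carbons become C2 and C1 at the ketone oxidation level, closes the ring in one operation; tautomerisation returns the hydroquinone as a C3=C4 styrene. A chiral phosphoric acid transfer hydrogenation through the ortho-quinone methide then sets C4, and dithioketal hydrolysis releases the ketone. The precursor is a 2-(1-arylvinyl)benzoquinone generated in situ.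

Key step: step 6

Remark: 5-methoxynaphthalen-1-ol and 1,1-bis(methylsulfanyl)ethene are taken as purchasable building blocks.
Remark: the stereocentre C4 of the target is (S) by CIP analysis; the sense of induction in step 7 is assigned by analogy with related ortho-hydroxystyrene reductions, so the catalyst antipode is fixed in a first run.

Step 1
Reactants: 1 5-methoxynaphthalen-1-ol
Product: 2 4-bromo-5-methoxynaphthalen-1-ol
Conditions: NBS (1.0 equiv), MeCN, −30 °C to 0 °C, dark
Reagents that add atoms: N-bromosuccinimide, O=C1CCC(=O)N1Br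
Why: Electrophilic aromatic bromination should go para to the free hydroxyl group, the strongest activator, which is C4 (an alpha position, peri to the methoxy group), because NBS in acetonitrile is para-selective for naphthols and the methoxy-bearing ring is less activated.

Step 2
Reactants: 2 4-bromo-5-methoxynaphthalen-1-ol
Product: 3 1-bromo-8-methoxy-4-(methoxymethoxy)naphthalene
Conditions: MOMCl, i-Pr2NEt, CH2Cl2, 0 °C to rt
Reagents that add atoms: chloromethyl methyl ether, COCCl
Why: O-Alkylation of the naphthol (methoxymethyl ether formation) should give an ether that survives the strong base of step 5 and the quinone stage of step 6 and is removed by acid in step 8.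

Step 3
Reactants: 4 1-(2,5-dihydroxyphenyl)ethan-1-one
Product: 5 1-{2,5-bis[(tert-butyldimethylsilyl)oxy]phenyl}ethan-1-one
Conditions: TBSCl, imidazole, DMF, 40 °C
Reagents that add atoms: tert-butyldimethylsilyl chloride, CC(C)(C)[Si](C)(C)Cl
Why: Silyl ether formation on both phenols should mask the hydroquinone in a form that tolerates hydrazone formation and is removed by fluoride without acid.

Step 4
Reactants: 5 1-{2,5-bis[(tert-butyldimethylsilyl)oxy]phenyl}ethan-1-one
Product: 6 N'-(1-{2,5-bis[(tert-butyldimethylsilyl)oxy]phenyl}ethylidene)-4-methylbenzenesulfonohydrazide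
Conditions: TsNHNH2, EtOH, 60 °C
Reagents that add atoms: 4-methylbenzenesulfonohydrazide, Cc1ccc(cc1)S(=O)(=O)NN
Why: Condensation of the aryl methyl ketone with the sulfonyl hydrazide (hydrazone formation) should give the carbene precursor for the cross-coupling.

Step 5
Reactants: 3 1-bromo-8-methoxy-4-(methoxymethoxy)naphthalene, 6 N'-(1-{2,5-bis[(tert-butyldimethylsilyl)oxy]phenyl}ethylidene)-4-methylbenzenesulfonohydrazide
Product: 8 2-{1-[8-methoxy-4-(methoxymethoxy)naphthalen-1-yl]ethenyl}benzene-1,4-diol, via bis-silyl diarylethene 7 (not isolated)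
Conditions: Pd2(dba)3 (2.5 mol%), 2-dicyclohexylphosphino-2',4',6'-triisopropylbiphenyl (XPhos, 10 mol%), LiOtBu, 1,4-dioxane, 100 °C; then Bu4NF, AcOH, THF, 0 °C to rt, under Ar
Reagents that add atoms: none
Why: In this Barluenga cross-coupling the hydrazone should give a diazoalkane in situ, carbene formation on the arylpalladium bromide followed by aryl migration and beta-hydride elimination from the methyl group can give only the 1,1-diarylethene, and fluoride then frees the hydroquinone under conditions that never protonate the electron-rich alkene.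

Step 6
Reactants: 8 2-{1-[8-methoxy-4-(methoxymethoxy)naphthalen-1-yl]ethenyl}benzene-1,4-diol, 9 1,1-bis(methylsulfanyl)ethene
Product: 12 4-[8-methoxy-4-(methoxymethoxy)naphthalen-1-yl]-1,1-bis(methylsulfanyl)-1,2-dihydronaphthalene-5,8-diol, via vinylquinone 10 (not isolated), via isoquinone methide cycloadduct 11 (not isolated)
Conditions: Ag2O, MgSO4, CH2Cl2, rt, dark; filter; then 9 (3 equiv), CH2Cl2, rt; then silica gel, under Ar
Reagents that add atoms: none
Why: Ag2O should oxidise only the hydroquinone, and the resulting 2-(1-arylvinyl)benzoquinone 10 reacts as an electron-poor diene (C3=C4–C4a=C8a) with the electron-rich ketene dithioacetal in an inverse-electron-demand Diels–Alder reaction, the closest known type being the vinylquinone Diels–Alder reaction with enol ethers and ketene acetals. The six-membered ring C1–C2–C3–C4–C4a–C8a closes by a concerted but asynchronous [4+2] cycloaddition (in its stepwise limit a 6-(enolexo)-exo-trig attack of C8a on the thionium carbon C1), which forms C2–C3 and C1–C8a together. Regioselectivity is needed and is secured by polarity: C3 is the vinylogous acceptor terminus of the C8 carbonyl and carries the largest LUMO coefficient, while the CH2 carbon of the dithioacetal is its nucleophilic end, so the sulfur-bearing carbon should end on C8a. The only stereocentre formed (C8a of cycloadduct 11) is erased when 11 aromatises by proton shifts to hydroquinone 12, so C4 stays planar and is set in step 7. Two sulfur substituents were chosen because a dithioketal, unlike an O,O-ketal, does not ionise under the acid of the next step, which blocks loss of the C1 substituent and aromatisation of the new ring.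

Step 7
Reactants: 12 4-[8-methoxy-4-(methoxymethoxy)naphthalen-1-yl]-1,1-bis(methylsulfanyl)-1,2-dihydronaphthalene-5,8-diol
Product: 13 (4S)-4-[8-methoxy-4-(methoxymethoxy)naphthalen-1-yl]-1,1-bis(methylsulfanyl)-1,2,3,4-tetrahydronaphthalene-5,8-diol
Conditions: (R)-3,3'-bis(2,4,6-triisopropylphenyl)-1,1'-binaphthalene-2,2'-diyl hydrogen phosphate (5 mol%; antipode if required, see remark), diethyl 2,6-dimethyl-1,4-dihydropyridine-3,5-dicarboxylate (Hantzsch ester, 1.5 equiv), CH2Cl2, 0 °C, under Ar
Reagents that add atoms: none
Why: In this chiral phosphoric acid catalysed transfer hydrogenation of an ortho-hydroxystyrene, protonation at C3 should give an ortho-quinone methide (diarylmethyl cation) held by hydrogen bonds from O5–H to the chiral phosphate, and the Hantzsch ester delivers hydride to one face of C4, so the catalyst controls the new (S) stereocentre.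

Step 8
Reactants: 13 (4S)-4-[8-methoxy-4-(methoxymethoxy)naphthalen-1-yl]-1,1-bis(methylsulfanyl)-1,2,3,4-tetrahydronaphthalene-5,8-diol
Product: 15 (4S)-5,8-dihydroxy-4-(4-hydroxy-8-methoxynaphthalen-1-yl)-3,4-dihydronaphthalen-1(2H)-one, via methoxymethyl-protected tetralone 14 (not isolated)
Conditions: MeI (20 equiv), MeCN/H2O (4:1), 45 °C; then 1 M HCl, 30 °C, under Ar
Reagents that add atoms: water, O
Why: Alkylative dithioketal hydrolysis should work because S-methylation turns each methylsulfanyl group into a leaving group and water captures the thionium ion to give the hydrogen-bonded aryl ketone, while the acid set free (completed with HCl) cleaves the methoxymethyl ether by acetal hydrolysis and the non-enolisable C4 centre keeps its configuration.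

**Compound list**

1 | 5-methoxynaphthalen-1-ol | COc1cccc2c(O)cccc12 | starting material
2 | 4-bromo-5-methoxynaphthalen-1-ol | COc1cccc2c(O)ccc(Br)c12 | intermediate
3 | 1-bromo-8-methoxy-4-(methoxymethoxy)naphthalene | COc1cccc2c(OCOC)ccc(Br)c12 | intermediate
4 | 1-(2,5-dihydroxyphenyl)ethan-1-one | CC(=O)c1cc(O)ccc1O | starting material
5 | 1-{2,5-bis[(tert-butyldimethylsilyl)oxy]phenyl}ethan-1-one | CC(=O)c1cc(O[Si](C)(C)C(C)(C)C)ccc1O[Si](C)(C)C(C)(C)C | intermediate
6 | N'-(1-{2,5-bis[(tert-butyldimethylsilyl)oxy]phenyl}ethylidene)-4-methylbenzenesulfonohydrazide | CC(=NNS(=O)(=O)c1ccc(C)cc1)c1cc(O[Si](C)(C)C(C)(C)C)ccc1O[Si](C)(C)C(C)(C)C | intermediate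
7 | 1-(1-{2,5-bis[(tert-butyldimethylsilyl)oxy]phenyl}ethenyl)-8-methoxy-4-(methoxymethoxy)naphthalene | COc1cccc2c(OCOC)ccc(C(=C)c3cc(O[Si](C)(C)C(C)(C)C)ccc3O[Si](C)(C)C(C)(C)C)c12 | intermediate
8 | 2-{1-[8-methoxy-4-(methoxymethoxy)naphthalen-1-yl]ethenyl}benzene-1,4-diol | COc1cccc2c(OCOC)ccc(C(=C)c3cc(O)ccc3O)c12 | intermediate
9 | 1,1-bis(methylsulfanyl)ethene | C=C(SC)SC | starting material
10 | 2-{1-[8-methoxy-4-(methoxymethoxy)naphthalen-1-yl]ethenyl}cyclohexa-2,5-diene-1,4-dione | COc1cccc2c(OCOC)ccc(C(=C)C3=CC(=O)C=CC3=O)c12 | intermediate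
11 | 8-[8-methoxy-4-(methoxymethoxy)naphthalen-1-yl]-5,5-bis(methylsulfanyl)-4a,5,6,7-tetrahydronaphthalene-1,4-dione (racemic at the ring-fusion CH) | COc1cccc2c(OCOC)ccc(C3=C4C(=O)C=CC(=O)C4C(SC)(SC)CC3)c12 | intermediate
12 | 4-[8-methoxy-4-(methoxymethoxy)naphthalen-1-yl]-1,1-bis(methylsulfanyl)-1,2-dihydronaphthalene-5,8-diol | COc1cccc2c(OCOC)ccc(C3=CCC(SC)(SC)c4c(O)ccc(O)c34)c12 | intermediate
13 | (4S)-4-[8-methoxy-4-(methoxymethoxy)naphthalen-1-yl]-1,1-bis(methylsulfanyl)-1,2,3,4-tetrahydronaphthalene-5,8-diol | COc1cccc2c(OCOC)ccc([C@@H]3CCC(SC)(SC)c4c(O)ccc(O)c43)c12 | intermediate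
14 | (4S)-5,8-dihydroxy-4-[8-methoxy-4-(methoxymethoxy)naphthalen-1-yl]-3,4-dihydronaphthalen-1(2H)-one | COc1cccc2c(OCOC)ccc([C@@H]3CCC(=O)c4c(O)ccc(O)c43)c12 | intermediate
15 | (4S)-5,8-dihydroxy-4-(4-hydroxy-8-methoxynaphthalen-1-yl)-3,4-dihydronaphthalen-1(2H)-one | COc1cccc2c(O)ccc([C@@H]3CCC(=O)c4c(O)ccc(O)c43)c12 | target

**Totals.** Total step count: 8. Longest linear sequence: 6 steps (1, 2, 5, 6, 7, 8 from compound 1; equally 3, 4, 5, 6, 7, 8 from compound 4).

**Steps most likely to fail**

Step 6. What may go wrong: addition of the dithioacetal to the free ring positions C6/C7 of the quinone instead of cycloaddition, self-dimerisation of the vinylquinone, redox exchange between product hydroquinone and unreacted quinone, or loss of methanethiol from the cycloadduct with aromatisation of the new ring. Fallback, setting out from 8: the same Ag2O oxidation gives 10, which is combined with tert-butyl(dimethyl)(vinyloxy)silane, an enol ether of the dienophile class best documented for vinylquinones. The same two bonds form and the product is the 1-silyloxy-1,2-dihydronaphthalene-5,8-diol F1. The phosphoric acid/Hantzsch ester reduction of step 7 then gives the (4S)-tetrahydronaphthalenediol F2 as both C1 epimers. Ac2O in pyridine gives the silyloxy diacetate F3, HF·pyridine in THF frees the C1 alcohol in the hydroxy diacetate F4, and Dess–Martin periodinane with NaHCO3 in CH2Cl2 gives the ketone diacetate F5. K2CO3 in degassed MeOH at 0 °C removes the acetates and the route is rejoined at 14, which 1 M HCl converts to 15 as in the second stage of step 8.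

Step 7. What may go wrong: poor facial selectivity, because the cation at C4 is crowded by the peri-methoxy group and can be stabilised from the alkoxynaphthyl side, which loosens its contact with the phosphate; neighbouring-group attack of the peri-methoxy oxygen on the cation is a second drain. Fallback, setting out from 12: reduction with achiral (PhO)2PO2H and the Hantzsch ester gives the racemic tetrahydronaphthalenediol F6, which is resolved by preparative supercritical-fluid chromatography on a chiral stationary phase; the (S)-enantiomer is 13, where the route is rejoined.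

Step 5. What may go wrong: stalling of the coupling at the peri-hindered bromide (slow oxidative addition or slow aryl migration to the crowded carbene) and early loss of silyl groups to the base. Fallback, setting out from 5 and 3: ketone 5 is converted with KN(SiMe3)2 and PhNTf2 in THF at −78 °C into the enol triflate F7, and bromide 3 with B2pin2, PdCl2(dppf) and KOAc in dioxane into the pinacol boronate F8. Suzuki–Miyaura coupling with Pd(OAc)2, 2-dicyclohexylphosphino-2',6'-dimethoxybiphenyl (SPhos) and K3PO4 in toluene/H2O joins them, and the route is rejoined at 7, which is desilylated to 8 as in the second stage of step 5.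

Further compounds
F1 | step 6 | 1-[(tert-butyldimethylsilyl)oxy]-4-[8-methoxy-4-(methoxymethoxy)naphthalen-1-yl]-1,2-dihydronaphthalene-5,8-diol (racemic at C1) | COc1cccc2c(OCOC)ccc(C3=CCC(O[Si](C)(C)C(C)(C)C)c4c(O)ccc(O)c34)c12
F2 | step 6 | (4S)-1-[(tert-butyldimethylsilyl)oxy]-4-[8-methoxy-4-(methoxymethoxy)naphthalen-1-yl]-1,2,3,4-tetrahydronaphthalene-5,8-diol (both C1 epimers) | COc1cccc2c(OCOC)ccc([C@@H]3CCC(O[Si](C)(C)C(C)(C)C)c4c(O)ccc(O)c43)c12
F3 | step 6 | (5S)-8-[(tert-butyldimethylsilyl)oxy]-5-[8-methoxy-4-(methoxymethoxy)naphthalen-1-yl]-5,6,7,8-tetrahydronaphthalene-1,4-diyl diacetate (both C8 epimers) | COc1cccc2c(OCOC)ccc([C@@H]3CCC(O[Si](C)(C)C(C)(C)C)c4c(OC(C)=O)ccc(OC(C)=O)c43)c12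
F4 | step 6 | (5S)-8-hydroxy-5-[8-methoxy-4-(methoxymethoxy)naphthalen-1-yl]-5,6,7,8-tetrahydronaphthalene-1,4-diyl diacetate (both C8 epimers) | COc1cccc2c(OCOC)ccc([C@@H]3CCC(O)c4c(OC(C)=O)ccc(OC(C)=O)c43)c12
F5 | step 6 | (5S)-5-[8-methoxy-4-(methoxymethoxy)naphthalen-1-yl]-8-oxo-5,6,7,8-tetrahydronaphthalene-1,4-diyl diacetate | COc1cccc2c(OCOC)ccc([C@@H]3CCC(=O)c4c(OC(C)=O)ccc(OC(C)=O)c43)c12
F6 | step 7 | 4-[8-methoxy-4-(methoxymethoxy)naphthalen-1-yl]-1,1-bis(methylsulfanyl)-1,2,3,4-tetrahydronaphthalene-5,8-diol (racemate) | COc1cccc2c(OCOC)ccc(C3CCC(SC)(SC)c4c(O)ccc(O)c43)c12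
F7 | step 5 | 1-{2,5-bis[(tert-butyldimethylsilyl)oxy]phenyl}ethenyl trifluoromethanesulfonate | C=C(OS(=O)(=O)C(F)(F)F)c1cc(O[Si](C)(C)C(C)(C)C)ccc1O[Si](C)(C)C(C)(C)C
F8 | step 5 | 2-[8-methoxy-4-(methoxymethoxy)naphthalen-1-yl]-4,4,5,5-tetramethyl-1,3,2-dioxaborolane | COc1cccc2c(OCOC)ccc(B3OC(C)(C)C(C)(C)O3)c12
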